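## Retrosynthetic overview

1. Rings A and B are bought as arenes; ring C is the only ring made, and it is closed last.
2. Ring B piece: veratraldehyde 1 + geranyl bromide 2 give, through 3, 4 and 5, the aldehyde 6. The disconnection is the aryl C2'–CH2 bond (in-situ-protected ortho-lithiation, then allylation).
3. Ring A piece: acetophenone 7 is joined to 6 at Cα=Cβ (trilithium enolate 8, aldolate 9) to give the free 2',6'-dihydroxychalcone 10, with no protecting groups.
4. Key disconnection O1–C2: 10 is closed to flavanone 11 by a chalcone-isomerase-like enantioselective oxa-Michael addition, which forms ring C and sets C2 (S) in the final step.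

The catalyst pseudo-enantiomer in step 3 is chosen to give the (2S) series; the sense is checked on the first run by chiral HPLC and CD against racemate.

## Route

Step 1
Reactants: 1 3,4-dimethoxybenzaldehyde (veratraldehyde); 2 geranyl bromide [(2E)-1-bromo-3,7-dimethylocta-2,6-diene]
Product: 6 2-[(2E)-3,7-dimethylocta-2,6-dien-1-yl]-3,4-dimethoxybenzaldehyde, via lithium α-amino alkoxide 3 (not isolated), via C2-aryllithium 4 (not isolated), via geranylated lithium α-amino alkoxide 5 (not isolated)
Conditions: Me2NCH2CH2NHMe, n-BuLi (1.1 equiv), THF, −20 °C; add 1; n-BuLi (2.0 equiv), −20 °C, 3 h; inverse addition to 2 (3.0 equiv), THF, −78 → 0 °C; cold 1 M HCl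
Reagents that add atoms: lithium N,N,N'-trimethylethylenediamide [Li]N(C)CCN(C)C; n-butyllithium [Li]CCCC (both add atoms only to the unisolated 3–5; nothing from them remains in 6)
Why: Comins in-situ α-amino alkoxide protection and directed ortho-metalation: the CH(OLi)NR2 group and the 3-OMe group together direct lithiation to C2, the aryllithium displaces bromide at the primary allylic carbon (SN2, E-olefin untouched), and acidic work-up collapses the hemiaminal back to the aldehyde; no stereocenter is formed.

Step 2
Reactants: 6 2-[(2E)-3,7-dimethylocta-2,6-dien-1-yl]-3,4-dimethoxybenzaldehyde; 7 1-(2,6-dihydroxy-4-methoxyphenyl)ethanone (2',6'-dihydroxy-4'-methoxyacetophenone)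
Product: 10 (2E)-1-(2,6-dihydroxy-4-methoxyphenyl)-3-{2-[(2E)-3,7-dimethylocta-2,6-dien-1-yl]-3,4-dimethoxyphenyl}prop-2-en-1-one, via trilithium enolate 8 (not isolated), via trilithium aldolate 9 (not isolated)
Conditions: 7, LiHMDS (3.2 equiv), THF, −78 °C, 1 h; 6 (1.0 equiv), −78 °C → rt, 16 h; ice-cold 1 M HCl; rapid chromatography or crystallisation
Reagents that add atoms: lithium hexamethyldisilazide [Li]N([Si](C)(C)C)[Si](C)(C)C (lithium only, in the unisolated 8 and 9; nothing remains in 10)
Why: Protecting-group-free Claisen–Schmidt aldol condensation through the phenoxide/enolate trianion: the enolate adds to the non-enolisable aldehyde, the aldolate eliminates (E1cB) to the thermodynamically favoured (E)-enone, and the strongly basic medium holds the product as the open-chain bis-phenoxide, so no racemic ring closure occurs before cold acidification.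

Step 3
Reactants: 10 (2E)-1-(2,6-dihydroxy-4-methoxyphenyl)-3-{2-[(2E)-3,7-dimethylocta-2,6-dien-1-yl]-3,4-dimethoxyphenyl}prop-2-en-1-one
Product: 11 (2S)-2-{2-[(2E)-3,7-dimethylocta-2,6-dien-1-yl]-3,4-dimethoxyphenyl}-5-hydroxy-7-methoxy-2,3-dihydro-4H-chromen-4-one (target CNP0332239.1)
Conditions: N-[3,5-bis(trifluoromethyl)phenyl]-N'-(9-deoxy-epi-quinidin-9-yl or 9-deoxy-epi-quinin-9-yl)thiourea (10 mol %; the pseudo-enantiomer that gives the 2S flavanone), toluene (0.05 M), 4 Å MS, −20 °C, 72 h; AcOH quench, SiO2
Reagents that add atoms: none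
Why: Proposed new method: chalcone-isomerase-mimetic enantioselective 6-endo-trig intramolecular oxa-Michael addition of a free 2',6'-dihydroxychalcone, in which the quinuclidine nitrogen deprotonates the non-chelated phenol (the other OH stays hydrogen-bonded to the carbonyl; the two OH groups are equivalent by aryl rotation), the thiourea N–H pair binds the carbonyl and developing enolate oxygen, and the chiral ion pair delivers the phenoxide to one face of the enone to set C2 as (S) under kinetic control at low temperature, where uncatalysed closure and retro-Michael racemisation are slow; the closest known reaction type is the bifunctional cinchona-thiourea-catalysed asymmetric oxa-Michael cyclisation of 2'-hydroxychalcones and of their α-carboxylate-activated analogues to flavanones.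

## Compound list

1 | 3,4-dimethoxybenzaldehyde (veratraldehyde) | COc1ccc(C=O)cc1OC | starting material
2 | geranyl bromide, (2E)-1-bromo-3,7-dimethylocta-2,6-diene | BrC/C=C(\C)CCC=C(C)C | starting material
3 | lithium α-amino alkoxide from 1 and LiN(Me)CH2CH2NMe2 (racemic at the carbinol carbon) | COc1ccc(C(O[Li])N(C)CCN(C)C)cc1OC | intermediate (not isolated)
4 | C2-lithiated derivative of 3 (aryllithium between the alkoxide carbon and 3-OMe) | COc1ccc(C(O[Li])N(C)CCN(C)C)c([Li])c1OC | intermediate (not isolated)
5 | 2-geranylated lithium α-amino alkoxide | COc1ccc(C(O[Li])N(C)CCN(C)C)c(C/C=C(\C)CCC=C(C)C)c1OC | intermediate (not isolated)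
6 | 2-[(2E)-3,7-dimethylocta-2,6-dien-1-yl]-3,4-dimethoxybenzaldehyde | COc1ccc(C=O)c(C/C=C(\C)CCC=C(C)C)c1OC | intermediate
7 | 1-(2,6-dihydroxy-4-methoxyphenyl)ethanone | CC(=O)c1c(O)cc(OC)cc1O | starting material
8 | trilithium enolate/bis-phenoxide of 7 | C=C(O[Li])c1c(O[Li])cc(OC)cc1O[Li] | intermediate (not isolated)
9 | trilithium aldolate of 8 and 6 (racemic at the carbinol carbon) | COc1cc(O[Li])c(C(=O)CC(O[Li])c2ccc(OC)c(OC)c2C/C=C(\C)CCC=C(C)C)c(O[Li])c1 | intermediate (not isolated)
10 | (2E)-1-(2,6-dihydroxy-4-methoxyphenyl)-3-{2-[(2E)-3,7-dimethylocta-2,6-dien-1-yl]-3,4-dimethoxyphenyl}prop-2-en-1-one (chalcone) | COc1cc(O)c(C(=O)/C=C/c2ccc(OC)c(OC)c2C/C=C(\C)CCC=C(C)C)c(O)c1 | intermediate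
11 | (2S)-2-{2-[(2E)-3,7-dimethylocta-2,6-dien-1-yl]-3,4-dimethoxyphenyl}-5-hydroxy-7-methoxy-2,3-dihydro-4H-chromen-4-one | COc1cc(O)c2c(c1)O[C@H](c1ccc(OC)c(OC)c1C/C=C(\C)CCC=C(C)C)CC2=O | target

## Summary and risks

Total step count: 3. Longest linear sequence: 3 steps (1 → 6 → 10 → 11).

Step 3 is the most likely to fail. High ee on an unactivated chalcone with an electron-rich, ortho-substituted B ring is not established, and the reaction is reversible, so ee can erode at high conversion. Fallback: setting out from 10, close the ring without induction (NaOAc, EtOH, reflux) to the racemic flavanone F1, then resolve by preparative chiral SFC on an amylose carbamate phase, which comes back to the route at 11. The unwanted (2R)-enantiomer F2 is reopened to the chalcone bis-phenoxide (aq KOH/EtOH, then cold acidification) and re-enters at 10.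

Step 1 is next. The hindered aryllithium must be allylated while excess n-BuLi is present, which risks Wurtz-type by-products, lateral metalation of the new benzylic/allylic CH2, and some SN2' product. Fallback: setting out from 1 through the same aryllithium 4, quench with iodine instead of 2 to give the iodinated lithium α-amino alkoxide F3, which is hydrolysed on work-up to 2-iodo-3,4-dimethoxybenzaldehyde F4. Separately, 2 is converted with Bu3SnLi (THF, −78 °C) into tributyl[(2E)-3,7-dimethylocta-2,6-dien-1-yl]stannane F5. Stille coupling of F4 with F5 (Pd2(dba)3, AsPh3, CuI, DMF, 60 °C) forms the aryl–CH2 bond by cross-coupling instead of SN2 and comes back at 6.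

Step 2 is third. The trianion may be poorly soluble or react sluggishly with the hindered aldehyde, and any free LiHMDS could isomerise the skipped diene. Fallback: setting out from 7, protect the one non-chelated phenol (MOMCl, i-Pr2NEt, CH2Cl2, 0 °C) to give 1-[2-hydroxy-4-methoxy-6-(methoxymethoxy)phenyl]ethanone F6. Condense F6 with 6 under classical Claisen–Schmidt conditions (50% aq KOH, EtOH, rt) to the MOM-protected chalcone F7. Remove the MOM group (3 M HCl, MeOH, rt), and reopen any flavanone formed with aq KOH followed by cold acidification, which comes back at 10.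

## Further compounds

F1 | step 3 | racemic 2-{2-[(2E)-3,7-dimethylocta-2,6-dien-1-yl]-3,4-dimethoxyphenyl}-5-hydroxy-7-methoxy-2,3-dihydro-4H-chromen-4-one | COc1cc(O)c2c(c1)OC(c1ccc(OC)c(OC)c1C/C=C(\C)CCC=C(C)C)CC2=O
F2 | step 3 | (2R)-2-{2-[(2E)-3,7-dimethylocta-2,6-dien-1-yl]-3,4-dimethoxyphenyl}-5-hydroxy-7-methoxy-2,3-dihydro-4H-chromen-4-one | COc1cc(O)c2c(c1)O[C@@H](c1ccc(OC)c(OC)c1C/C=C(\C)CCC=C(C)C)CC2=O
F3 | step 1 | 2-iodinated lithium α-amino alkoxide (from 4 and iodine) | COc1ccc(C(O[Li])N(C)CCN(C)C)c(I)c1OC
F4 | step 1 | 2-iodo-3,4-dimethoxybenzaldehyde | COc1ccc(C=O)c(I)c1OC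
F5 | step 1 | tributyl[(2E)-3,7-dimethylocta-2,6-dien-1-yl]stannane | CCCC[Sn](CCCC)(CCCC)C/C=C(\C)CCC=C(C)C
F6 | step 2 | 1-[2-hydroxy-4-methoxy-6-(methoxymethoxy)phenyl]ethanone | CC(=O)c1c(O)cc(OC)cc1OCOC
F7 | step 2 | (2E)-1-[2-hydroxy-4-methoxy-6-(methoxymethoxy)phenyl]-3-{2-[(2E)-3,7-dimethylocta-2,6-dien-1-yl]-3,4-dimethoxyphenyl}prop-2-en-1-one | COCOc1cc(OC)cc(O)c1C(=O)/C=C/c1ccc(OC)c(OC)c1C/C=C(\C)CCC=C(C)C
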